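**Retrosynthetic overview**
1. Target ⇐ 9-epi-alcohol 19 by C9 oxidation and hydroxyl-directed reduction; the C5 tiglate ⇐ SN2 opening of a 1,5-epoxide by tiglate; epoxide and cis-γ-lactone ⇐ iodolactonization of cycloheptenyl acrylic acid 13.
2. C1 carbinol and crotonoyl chain ⇐ 1,2-addition of 1-lithio-1-methoxybutadiene to cyclohept-2-enone 10.
3. Seven-membered ring ⇐ chlorocarbene [2+1] cycloaddition to silyl enol ether 6, then 2π-electrocyclic opening of the chlorocyclopropane (key step).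
4. Cyclohexanone 5 (C10 set) ⇐ cis-carveol epoxide by stereospecific 1,2-hydride shift ⇐ (R)-carvone, the only source of chirality.
5. Ring order: cyclohexane (bought) → cycloheptenone (step 5) → γ-lactone (step 9).

Assumption: ring positions are described with xanthanolide locants (ring C1, C5–C10; lactone C11–C13; enone chain C2–C4, C15); β is the face of the C7 side chain, α the opposite face.

**Step 1**
Reactants: 1 (R)-(−)-carvone
Product: 2 (−)-cis-carveol
Conditions: NaBH4, CeCl3·7H2O, MeOH, −20 °C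
Reagents that add atoms: none
Why: Luche 1,2-reduction; hydride adds anti to the isopropenyl group, so the new hydroxyl is cis to it.

**Step 2**
Reactants: 2 (−)-cis-carveol
Product: 3 (1R,2R,4S,6S)-1-methyl-4-(prop-1-en-2-yl)-7-oxabicyclo[4.1.0]heptan-2-ol
Conditions: VO(acac)2 (cat.), t-BuOOH, CH2Cl2, 0 °C to rt
Reagents that add atoms: tert-butyl hydroperoxide CC(C)(C)OO
Why: Hydroxyl-directed vanadium-catalysed epoxidation delivers oxygen syn to the OH and only to the allylic alkene, leaving the isopropenyl group untouched.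

**Step 3**
Reactants: 3 (1R,2R,4S,6S)-1-methyl-4-(prop-1-en-2-yl)-7-oxabicyclo[4.1.0]heptan-2-ol
Product: 5 (2S,3S,5R)-3-(tert-butyldimethylsilyloxy)-2-methyl-5-(prop-1-en-2-yl)cyclohexan-1-one, via silyl ether of the epoxy alcohol 4 (not isolated)
Conditions: t-BuMe2SiOTf, i-Pr2NEt, CH2Cl2, −78 to −40 °C
Reagents that add atoms: tert-butyldimethylsilyl trifluoromethanesulfonate CC(C)(C)[Si](C)(C)OS(=O)(=O)C(F)(F)F
Why: Silyl-triflate-promoted semipinacol (non-aldol aldol) rearrangement; the carbinol hydride, anti to the epoxide C–O bond, shifts to the tertiary carbon with inversion, which sets C10 (methyl cis to isopropenyl) and leaves C9–O β as its silyl ether (inverted in steps 12–13).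

**Step 4**
Reactants: 5 (2S,3S,5R)-3-(tert-butyldimethylsilyloxy)-2-methyl-5-(prop-1-en-2-yl)cyclohexan-1-one
Product: 6 (3R,5S,6S)-5-(tert-butyldimethylsilyloxy)-6-methyl-3-(prop-1-en-2-yl)-1-(trimethylsilyloxy)cyclohex-1-ene
Conditions: LiN(i-Pr)2, THF, −78 °C; Me3SiCl
Reagents that add atoms: chlorotrimethylsilane C[Si](C)(C)Cl
Why: Kinetic enolization removes the axial proton of the CH2 side (the C2–H is equatorial and hindered), so the axial methyl centre is not epimerized and the enol ether forms away from it.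

**Step 5**
Reactants: 6 (3R,5S,6S)-5-(tert-butyldimethylsilyloxy)-6-methyl-3-(prop-1-en-2-yl)-1-(trimethylsilyloxy)cyclohex-1-ene
Product: 8 (4R,6S,7S)-6-(tert-butyldimethylsilyloxy)-7-methyl-4-(prop-1-en-2-yl)cyclohept-2-en-1-one, via chlorocyclopropane 7 (not isolated)
Conditions: CH2Cl2, NaN(SiMe3)2, pentane, −30 °C to rt; then PhMe, 110 °C
Reagents that add atoms: dichloromethane ClCCl
Why: Chlorocarbene [2+1] cycloaddition to the electron-rich enol ether, then thermal disrotatory 2π-electrocyclic opening of the chlorocyclopropane with loss of Me3SiCl, gives the ring-expanded enone without touching a stereocentre.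

**Step 6**
Reactants: 8 (4R,6S,7S)-6-(tert-butyldimethylsilyloxy)-7-methyl-4-(prop-1-en-2-yl)cyclohept-2-en-1-one
Product: 9 (4R,6S,7S)-6-(tert-butyldimethylsilyloxy)-4-(3-hydroxyprop-1-en-2-yl)-7-methylcyclohept-2-en-1-one
Conditions: SeO2 (cat.), t-BuOOH, CH2Cl2, rt
Reagents that add atoms: tert-butyl hydroperoxide CC(C)(C)OO
Why: SeO2 allylic oxidation (ene reaction, then [2,3]-sigmatropic shift) of the 1,1-disubstituted alkene takes place at CH3 rather than the methine; the enone alkene is inert.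

**Step 7**
Reactants: 9 (4R,6S,7S)-6-(tert-butyldimethylsilyloxy)-4-(3-hydroxyprop-1-en-2-yl)-7-methylcyclohept-2-en-1-one
Product: 10 2-[(1R,5S,6S)-6-(tert-butyldimethylsilyloxy)-5-methyl-4-oxocyclohept-2-en-1-yl]prop-2-enoic acid
Conditions: NaClO2, NaOCl (cat.), 2,2,6,6-tetramethylpiperidin-1-oxyl (cat.), MeCN/NaH2PO4–Na2HPO4 buffer (pH 6.7), 35 °C
Reagents that add atoms: sodium chlorite [Na+].[O-]Cl=O
Why: Oxoammonium-catalysed oxidation of the primary allylic alcohol through the enal to the acid at near-neutral pH leaves the silyl ether and the epimerizable C10 intact.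

**Step 8**
Reactants: 10 2-[(1R,5S,6S)-6-(tert-butyldimethylsilyloxy)-5-methyl-4-oxocyclohept-2-en-1-yl]prop-2-enoic acid; 11 (E)-1-methoxybuta-1,3-diene
Product: 13 hydroxy enone acid (1β-OH; 1α-crotonoyl), via dienyl ether adduct 12 (not isolated)
Conditions: 11 (2.5 equiv), t-BuLi, THF, −78 °C; add 10, −78 °C; then 0.5 M HCl, THF, 0 °C
Reagents that add atoms: water O
Why: The α-alkoxyvinyllithium (first equivalent deprotonates the acid) adds 1,2 to the enone from the α-face, opposite the C10 methyl, C9 silyloxy and C7 chain that all lie β, and acid hydrolysis of the dienyl ether (δ-protonation) unveils the (E)-crotonoyl ketone.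

**Step 9**
Reactants: 13 hydroxy enone acid
Product: 14 α-methylene iodolactone (6β-O cis-fused; 5α-I)
Conditions: I2, NaHCO3, MeCN/H2O, 0 °C, dark
Reagents that add atoms: iodine II
Why: 5-exo iodolactonization; the carboxylate on the β side chain attacks C6 anti to the iodonium, so the γ-lactone is cis-fused and iodine sits α at C5, trans to the C1 hydroxyl.

**Step 10**
Reactants: 14 α-methylene iodolactone
Product: 15 11,13-dihydro iodolactone (11R)
Conditions: H2 (1 atm), RhCl(PPh3)3 (cat.), PhH/EtOH, rt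
Reagents that add atoms: none
Why: Homogeneous hydrogenation reduces only the 1,1-disubstituted α-methylene lactone (the disubstituted crotonoyl alkene is much slower) from the convex face, putting H-11 cis to H-7.

**Step 11**
Reactants: 15 11,13-dihydro iodolactone; 16 tiglic acid
Product: 19 9-epi-target (9β-OH; 5α-tiglate), via epoxide 17 (not isolated), via silyl ether tiglate 18 (not isolated)
Conditions: 16 (4 equiv), Cs2CO3 (1.5 equiv), DMF, 60 °C; then HF·pyridine, THF, 0 °C to rt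
Reagents that add atoms: none
Why: Base closes the trans-iodohydrin to the β-1,5-epoxide (inversion at C5) and cesium tiglate opens it by SN2 at the secondary C5 (second inversion), so the tiglate ends α, trans to both C1–OH and C6–O, before fluoride removes the silyl ether.

**Step 12**
Reactants: 19 9-epi-target
Product: 20 9-ketone
Conditions: Dess–Martin periodinane, CH2Cl2, 0 °C to rt
Reagents that add atoms: none
Why: Dess–Martin oxidation of the only secondary alcohol (C9) under neutral conditions; the tertiary C1–OH and the C10 centre are untouched.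

**Step 13**
Reactants: 20 9-ketone
Product: 21 target, CNP0183494.2
Conditions: Me4NBH(OAc)3, MeCN/AcOH, −30 °C
Reagents that add atoms: none
Why: Evans–Saksena hydroxyl-directed reduction; the borohydride bound to the β C1–OH delivers hydride to the β-face of the C9 ketone, giving the 1,3-anti diol (9α-OH, 9R).

**Compound list**
1 | (R)-(−)-carvone; (5R)-2-methyl-5-(prop-1-en-2-yl)cyclohex-2-en-1-one | O=C1C(C)=CC[C@@H](C(C)=C)C1 | starting material
2 | (−)-cis-carveol; (1R,5R)-2-methyl-5-(prop-1-en-2-yl)cyclohex-2-en-1-ol | O[C@H]1C(C)=CC[C@@H](C(C)=C)C1 | intermediate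
3 | (1R,2R,4S,6S)-1-methyl-4-(prop-1-en-2-yl)-7-oxabicyclo[4.1.0]heptan-2-ol (epoxide syn to OH) | O[C@H]1[C@@]2(C)O[C@H]2C[C@@H](C(C)=C)C1 | intermediate
4 | tert-butyldimethylsilyl ether of 3 (not isolated) | CC(C)(C)[Si](C)(C)O[C@H]1[C@@]2(C)O[C@H]2C[C@@H](C(C)=C)C1 | intermediate
5 | (2S,3S,5R)-3-(tert-butyldimethylsilyloxy)-2-methyl-5-(prop-1-en-2-yl)cyclohexan-1-one (all three substituents cis) | O=C1[C@@H](C)[C@@H](O[Si](C)(C)C(C)(C)C)C[C@@H](C(C)=C)C1 | intermediate
6 | (3R,5S,6S)-5-(tert-butyldimethylsilyloxy)-6-methyl-3-(prop-1-en-2-yl)-1-(trimethylsilyloxy)cyclohex-1-ene | C[Si](C)(C)OC=1[C@@H](C)[C@@H](O[Si](C)(C)C(C)(C)C)C[C@@H](C(C)=C)C=1 | intermediate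
7 | 7-chloro-1-(trimethylsilyloxy)bicyclo[4.1.0]heptane adduct of 6 (mixture at the three new centres; not isolated) | C[Si](C)(C)OC12[C@@H](C)[C@@H](O[Si](C)(C)C(C)(C)C)C[C@@H](C(C)=C)C1C2Cl | intermediate
8 | (4R,6S,7S)-6-(tert-butyldimethylsilyloxy)-7-methyl-4-(prop-1-en-2-yl)cyclohept-2-en-1-one | O=C1[C@@H](C)[C@@H](O[Si](C)(C)C(C)(C)C)C[C@@H](C(C)=C)C=C1 | intermediate
9 | (4R,6S,7S)-6-(tert-butyldimethylsilyloxy)-4-(3-hydroxyprop-1-en-2-yl)-7-methylcyclohept-2-en-1-one | O=C1[C@@H](C)[C@@H](O[Si](C)(C)C(C)(C)C)C[C@@H](C(=C)CO)C=C1 | intermediate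
10 | 2-[(1R,5S,6S)-6-(tert-butyldimethylsilyloxy)-5-methyl-4-oxocyclohept-2-en-1-yl]prop-2-enoic acid | O=C1[C@@H](C)[C@@H](O[Si](C)(C)C(C)(C)C)C[C@@H](C(=C)C(=O)O)C=C1 | intermediate
11 | (E)-1-methoxybuta-1,3-diene | CO/C=C/C=C | starting material
12 | 1,2-adduct of 10: C1 tertiary alcohol bearing a 1-methoxybuta-1,3-dien-1-yl group (not isolated) | C=CC=C(OC)[C@]1(O)[C@@H](C)[C@@H](O[Si](C)(C)C(C)(C)C)C[C@@H](C(=C)C(=O)O)C=C1 | intermediate
13 | 2-{4-[(E)-but-2-enoyl]-6-(tert-butyldimethylsilyloxy)-4-hydroxy-5-methylcyclohept-2-en-1-yl}prop-2-enoic acid; 1β-OH, 1α-crotonoyl, 10β-Me, 9β-OSi, 7β-chain | C/C=C/C(=O)[C@]1(O)[C@@H](C)[C@@H](O[Si](C)(C)C(C)(C)C)C[C@@H](C(=C)C(=O)O)C=C1 | intermediate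
14 | 7-[(E)-but-2-enoyl]-5-(tert-butyldimethylsilyloxy)-7-hydroxy-8-iodo-6-methyl-3-methyleneoctahydro-2H-cyclohepta[b]furan-2-one; cis-fused, 6β-O, 5α-I | C/C=C/C(=O)[C@]1(O)[C@@H](C)[C@@H](O[Si](C)(C)C(C)(C)C)C[C@@H]2[C@@H](OC(=O)C2=C)[C@@H]1I | intermediate
15 | 11,13-dihydro derivative of 14 (3-methyl lactone, 11R, H-11 cis to H-7) | C/C=C/C(=O)[C@]1(O)[C@@H](C)[C@@H](O[Si](C)(C)C(C)(C)C)C[C@@H]2[C@@H](OC(=O)[C@@H]2C)[C@@H]1I | intermediate
16 | tiglic acid; (E)-2-methylbut-2-enoic acid | C/C=C(\C)C(=O)O | starting material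
17 | 1β,5β-epoxide from 15 (not isolated) | C/C=C/C(=O)[C@]12[C@@H](C)[C@@H](O[Si](C)(C)C(C)(C)C)C[C@@H]3[C@@H](OC(=O)[C@@H]3C)[C@H]1O2 | intermediate
18 | 9-O-tert-butyldimethylsilyl ether of 19 (not isolated) | C/C=C/C(=O)[C@]1(O)[C@@H](C)[C@@H](O[Si](C)(C)C(C)(C)C)C[C@@H]2[C@@H](OC(=O)[C@@H]2C)[C@@H]1OC(=O)/C(C)=C/C | intermediate
19 | 9-epi-target (9β-OH); (3R,3aS,5S,6S,7S,8S,8aR)-7-[(E)-but-2-enoyl]-5,7-dihydroxy-3,6-dimethyl-2-oxooctahydro-2H-cyclohepta[b]furan-8-yl (E)-2-methylbut-2-enoate | C/C=C/C(=O)[C@]1(O)[C@@H](C)[C@@H](O)C[C@@H]2[C@@H](OC(=O)[C@@H]2C)[C@@H]1OC(=O)/C(C)=C/C | intermediate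
20 | 9-ketone: 5-oxo analogue of 19 (C9 carbonyl; all other centres as in the target) | C/C=C/C(=O)[C@]1(O)[C@@H](C)C(=O)C[C@@H]2[C@@H](OC(=O)[C@@H]2C)[C@@H]1OC(=O)/C(C)=C/C | intermediate
21 | CNP0183494.2; (3R,3aS,5R,6S,7S,8S,8aR)-7-[(E)-but-2-enoyl]-5,7-dihydroxy-3,6-dimethyl-2-oxooctahydro-2H-cyclohepta[b]furan-8-yl (E)-2-methylbut-2-enoate | C/C=C/C(=O)[C@]1(O)[C@@H](C)[C@H](O)C[C@@H]2[C@@H](OC(=O)[C@@H]2C)[C@@H]1OC(=O)/C(C)=C/C | target

**Step count and risks**
Total steps: 13. Longest linear sequence: 13 (from 1; 11 and 16 are bought).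

The three steps most likely to fail:

- **Step 5** (carbene addition and electrocyclic opening). Chlorocarbene may also attack the isopropenyl group, and only the endo-chloro cyclopropane opens easily. The fallback sets out from 6. Cyclopropanation with Et2Zn and CH2I2 in CH2Cl2 at 0 °C gives the siloxycyclopropane F1. FeCl3 in DMF at 0 °C opens it by alkoxy-radical fragmentation to the 3-chlorocycloheptanone F2. NaOAc in MeOH then eliminates HCl, and the route is rejoined at 8.

- **Step 11** (carboxylate opening of the hindered 1,5-epoxide). The SN2 attack at C5 may be slow, and base may open the epoxide by elimination instead. The fallback sets out from 15. HF·pyridine frees the C9 alcohol, giving the iodolactone diol F3. Dess–Martin periodinane gives the C9 ketone F4. Ag2O in CH2Cl2 closes the 1,5-epoxide F5. Dilute aqueous HClO4 in THF opens it at C5 with inversion to the C1,C5-diol F6. Yamaguchi esterification (16, 2,4,6-trichlorobenzoyl chloride, Et3N, 4-(dimethylamino)pyridine) acylates the only secondary hydroxyl, and the route is rejoined at 20.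

- **Step 13** (directed reduction). The C1 hydroxyl is also α to the enone carbonyl, and ketone 20 can epimerize at C10 or undergo retro-aldol cleavage. The fallback sets out from 19. Mitsunobu reaction with chloroacetic acid (PPh3, diisopropyl azodicarboxylate, PhMe) inverts C9 directly to the 9α-chloroacetate F7. Thiourea and NaHCO3 in EtOH remove the chloroacetyl group while the tiglate and lactone stay, and the route is rejoined at 21.

**Further compounds**
F1 | step 5 | 1-(trimethylsilyloxy)bicyclo[4.1.0]heptane from 6 (siloxycyclopropane) | C[Si](C)(C)OC12[C@@H](C)[C@@H](O[Si](C)(C)C(C)(C)C)C[C@@H](C(C)=C)C1C2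
F2 | step 5 | 6-(tert-butyldimethylsilyloxy)-3-chloro-7-methyl-4-(prop-1-en-2-yl)cycloheptan-1-one | O=C1[C@@H](C)[C@@H](O[Si](C)(C)C(C)(C)C)C[C@@H](C(C)=C)C(Cl)C1
F3 | step 11 | 9-desilyl derivative of 15 (9β-OH iodolactone) | C/C=C/C(=O)[C@]1(O)[C@@H](C)[C@@H](O)C[C@@H]2[C@@H](OC(=O)[C@@H]2C)[C@@H]1I
F4 | step 11 | 9-keto iodolactone | C/C=C/C(=O)[C@]1(O)[C@@H](C)C(=O)C[C@@H]2[C@@H](OC(=O)[C@@H]2C)[C@@H]1I
F5 | step 11 | 9-keto 1β,5β-epoxide | C/C=C/C(=O)[C@]12[C@@H](C)C(=O)C[C@@H]3[C@@H](OC(=O)[C@@H]3C)[C@H]1O2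
F6 | step 11 | 9-keto 1β,5α-diol (des-tigloyl 20) | C/C=C/C(=O)[C@]1(O)[C@@H](C)C(=O)C[C@@H]2[C@@H](OC(=O)[C@@H]2C)[C@@H]1O
F7 | step 13 | 9-O-chloroacetyl derivative of 21 (9α-chloroacetate) | C/C=C/C(=O)[C@]1(O)[C@@H](C)[C@H](OC(=O)CCl)C[C@@H]2[C@@H](OC(=O)[C@@H]2C)[C@@H]1OC(=O)/C(C)=C/C
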